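Follow X.

| flask | X | L | remark | time |
|---|---|---|---|---|
| north | 0.70 M | 0.52 mol% | run made earlier |  |
| north-west | 0.47 M | 0.52 mol% | run made earlier |  |
| east | 1 M | 0.52 mol% | run made earlier |  |
| south-west | 0.70 M | 0.78 mol% | run made earlier |  |
| zeta | 0.70 M | 0.52 mol% | one stirred flow tank at steady state, fed with the mixture as stated, mean residence time 1.0 h |  |
| theta | 0.70 M (fed, over 0.800 h) | 0.52 mol% | a stirred flask in which X is dosed at a steady rate over 0.800 h without added volume, worked up at 1.0 h | 1.0 h |
| delta | 0.70 M | 0.52 mol% | everything together in a closed stirred flask, run for 1.0 h | 1.0 h |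
| epsilon | 0.70 M | 0.52 mol% | one stirred flow tank at steady state, fed with the mixture as stated, mean residence time 10.0 h |  |

| run | time / min | Q / % | X / % |
|---|---|---|---|
| north | 3.00 | 2 | 103 |
| north | 4.00 | 0 | 99 |
| north | 6.00 | 0 | 94 |
| north | 10.0 | 8 | 89 |
| north | 15.0 | 13 | 81 |
| north | 25.0 | 30 | 69 |
| north | 40.0 | 55 | 46 |
| north-west | 3.00 | 1 | 99 |
| north-west | 4.00 | 4 | 101 |
| north-west | 6.00 | 2 | 98 |
| north-west | 10.0 | 7 | 94 |
| north-west | 15.0 | 17 | 89 |
| north-west | 25.0 | 25 | 77 |
| north-west | 40.0 | 50 | 54 |
| east | 2.00 | 2 | 100 |
| east | 6.00 | 4 | 96 |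
| east | 10.0 | 9 | 91 |
| east | 15.0 | 18 | 82 |
| east | 20.0 | 24 | 69 |
| east | 30.0 | 44 | 54 |
| east | 40.0 | 60 | 41 |
| south-west | 8.00 | 6 | 89 |
| south-west | 15.0 | 21 | 79 |
| south-west | 20.0 | 34 | 66 |
| south-west | 30.0 | 56 | 48 |
| south-west | 40.0 | 71 | 29 |

(scatter of a reading: 2 percentage points)

- the stated concentrations are those of everything mixed, before any reaction; amounts are the same in each set-up
- the earlier runs were read with a standard deviation of 2 percentage points
- the feed brings no volume worth counting
- the earlier runs were made in a closed, stirred flask

- order of the set-ups by the amount of Q at the outlet or at the end, in percent of the X put in, highest first (zeta / theta / delta / epsilon)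
- amount of Q at the outlet or at the end, in percent of the X put in, zeta
- amount of Q at the outlet or at the end, in percent of the X put in, theta
- amount of Q at the outlet or at the end, in percent of the X put in, delta
- amount of Q at the outlet or at the end, in percent of the X put in, epsilon

X is the limiting reagent, so my ledger opens with the X charged and has two entries I can read. In the north run at 40.0 min, Q stands at 55% and X at 46%. Together they make 101% of the charge, and each reading scatters by 2 percentage points, so I book Q as the charge less the X left.

The X entry then needs one rate, which I write as -d[X]/dt = κ[X], a pseudo-first-order law. The north run gives 1.62 h⁻¹, and this is the late constant, the drop of ln[X] per hour between the last two readings of a run. The east run, at the same loading, reads 1.65 h⁻¹. Over the first 15.0 min of the north run the drop is 0.843 h⁻¹, less than the late constant, so κ is a reading of the later part of a run.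

Integrating from the 40.0 min reading, I book 26.8% of the X as left in delta, so I book Q at 73.2%. The tank balance leaves the fraction 1/(1+κτ), which books Q at 61.9% in zeta and 94.2% in epsilon. For theta I take κ from the first minute, though the early drop of 0.843 h⁻¹ is lower, and the dosing integral books Q at 59.5%.

The forecast reads the runs as “a background path plus autocatalysis by Q” and gives 69% for zeta, 49% for theta, 79% for delta and 97% for epsilon, in the order epsilon > delta > zeta > theta. My order is the same. My Q is lower than the forecast's in delta, zeta and epsilon, and higher in theta.

The flask gives 61.0% in zeta, 66.0% in theta, 76.2% in delta and 91.0% in epsilon, in the order epsilon > delta > theta > zeta. Here Z and G are forms of the catalyst: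

    G ⇌ Z + Q (K = 0.700 M, k = 11.7 min⁻¹)
    X + Z ⇌ G (K = 27.4 M⁻¹, k = 22.8 M⁻¹ min⁻¹)
    L → Z (k = 0.0536 min⁻¹)

Theta ends with 33.7% of its X left and stands above zeta. Read back through the tank balance, the 38.8% of X at the zeta outlet gives a constant of 1.58 h⁻¹, close to the late constant of 1.62 h⁻¹. The 8.72% of X at the epsilon outlet gives 1.05 h⁻¹, lower than the late constant.

(The numbers in the tables were computed for an exercise; the scatter is artificial.)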